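The eleven-membered ring is never closed; it is unveiled. In the target, oxygenated C11 and alkene carbon C4 flank carboxyl-bearing C5, so a transannular C5–C11 bond folds the ring into a cis-fused bicycle: a six-membered ring (C11, C1–C5) sharing C5–C11 with a seven-membered ring (C5–C11). Grob fragmentation of the tertiary C11 alkoxide against a C4 mesylate cuts that shared bond and, in one operation, delivers the medium ring, the C11 ketone and the C4=C5 enoate with C3 and C6 cis. The precursor is a bicyclo[5.4.0]undecane hydroxy ester with an equatorial C4 mesylate, a C5 allyl ester and a C7 silyl ether.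

Key step: step 12

Remark on numbering: all ring compounds carry the target's numbering (C1 methylene carbon, C4=C5 alkene with the carboxyl on C5, C7 acyloxy carbon, C9 gem-dimethyl carbon, C11 carbinol carbon). C7 keeps one spatial arrangement throughout; its CIP label reads R while the C10 iodide is present (12 to 14) and S otherwise.

Assumption: compounds 14 to 18 should form as two diastereomers that differ only in the sense of the C4/C5/C11 set relative to C7. Both have the same relative configuration within that set and both give 19 in step 12, so they are carried on together; names and SMILES show one of them.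

**Step 1**
Reactants: 1 2,2-dimethylpent-4-enoic acid
Product: 2 2,2-dimethylpent-4-en-1-ol
Conditions: LiAlH4, THF, 0 °C → rt
Reagents that add atoms: none
Why: Hydride reduction of a carboxylic acid to the primary alcohol; the isolated terminal alkene is inert to LiAlH4.

**Step 2**
Reactants: 2 2,2-dimethylpent-4-en-1-ol
Product: 3 5-iodo-4,4-dimethylpent-1-ene
Conditions: PPh3, I2, imidazole, toluene, 90 °C
Reagents that add atoms: iodine II
Why: Appel-type (Garegg–Samuelsson) iodination, in which the neopentyl alkoxyphosphonium salt collapses on heating by substitution without rearrangement; the iodide is the halide needed for the later Barbier closure.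

**Step 3**
Reactants: 3 5-iodo-4,4-dimethylpent-1-ene
Product: 5 racemic 2-(3-iodo-2,2-dimethylpropyl)oxirane, via bromohydrin 4 (not isolated)
Conditions: NBS, THF/H2O, 0 °C → rt; then 2 M NaOH, rt
Reagents that add atoms: water O
Why: Bromohydrin formation through the bromonium ion and base-induced closure to the epoxide (both regioisomeric bromohydrins give the same epoxide); a peracid is avoided because it would oxidise the alkyl iodide.

**Step 4**
Reactants: 5 racemic 2-(3-iodo-2,2-dimethylpropyl)oxirane
Product: 6 (S)-2-(3-iodo-2,2-dimethylpropyl)oxirane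
Conditions: (S,S)-(salen)Co(OAc) (0.5 mol%; salen = N,N'-bis(3,5-di-tert-butylsalicylidene)cyclohexane-1,2-diamine dianion), H2O (0.55 equiv), THF, 0 °C → rt
Reagents that add atoms: none
Why: Jacobsen hydrolytic kinetic resolution, in which the (S,S) catalyst should hydrolyse the (R)-epoxide selectively and leave the (S)-epoxide, so that C7 is fixed here as a single enantiomer.

**Step 5**
Reactants: 6 (S)-2-(3-iodo-2,2-dimethylpropyl)oxirane
Product: 7 (S)-1,5-diiodo-4,4-dimethylpentan-2-ol
Conditions: LiI, AcOH, THF, 0 °C → rt
Reagents that add atoms: lithium iodide [Li+].[I-]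
Why: Acid-assisted SN2 opening of the terminal epoxide by iodide at the unsubstituted carbon (future C6), which leaves the C7 stereocentre untouched.

**Step 6**
Reactants: 7 (S)-1,5-diiodo-4,4-dimethylpentan-2-ol
Product: 8 (S)-tert-butyl[(1,5-diiodo-4,4-dimethylpentan-2-yl)oxy]dimethylsilane
Conditions: TBSOTf, 2,6-lutidine, CH2Cl2, −78 → 0 °C
Reagents that add atoms: tert-butyldimethylsilyl triflate CC(C)(C)[Si](C)(C)OS(=O)(=O)C(F)(F)F
Why: Silylation of the secondary alcohol with a silyl triflate and a weak hindered base, mild enough that the iodohydrin does not close back to the epoxide.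

**Step 7**
Reactants: 8 (S)-tert-butyl[(1,5-diiodo-4,4-dimethylpentan-2-yl)oxy]dimethylsilane; 9 2,6-dimethoxybenzoic acid; 10 allyl bromide
Product: 13 allyl 1-[(2R)-2-(tert-butyldimethylsilyloxy)-5-iodo-4,4-dimethylpentyl]-2,6-dimethoxycyclohexa-2,5-diene-1-carboxylate, via Birch dianion 11 (not isolated), via lithium carboxylate 12 (not isolated)
Conditions: Li, NH3/THF, −78 °C; isoprene; 8, −78 °C; NH4Cl; NH3 off; then 10, DMF, rt
Reagents that add atoms: none
Why: Birch reductive alkylation, in which two-electron reduction of the benzoate gives the dienolate dianion that is alkylated at the ipso carbon (future C5) by the primary C6 iodide in an SN2 step while the neopentyl C10 iodide is inert to substitution, followed by O-allylation of the carboxylate; C7 is not touched.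

**Step 8**
Reactants: 13 allyl 1-[(2R)-2-(tert-butyldimethylsilyloxy)-5-iodo-4,4-dimethylpentyl]-2,6-dimethoxycyclohexa-2,5-diene-1-carboxylate
Product: 14 allyl (1S)-1-[(2R)-2-(tert-butyldimethylsilyloxy)-5-iodo-4,4-dimethylpentyl]-2-methoxy-6-oxocyclohex-2-ene-1-carboxylate (C11 ketone and C4 methyl enol ether; with its C5 epimer)
Conditions: 0.05 M HCl, THF/H2O, 0 °C
Reagents that add atoms: water O
Why: Acid-catalysed enol ether hydrolysis stopped at the mono stage, since the second enol ether would have to be protonated next to a carbon that now bears a ketone and an ester and should react far more slowly; C5 becomes a stereocentre without control, which is of no consequence.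

**Step 9**
Reactants: 14 allyl (1S)-1-[(2R)-2-(tert-butyldimethylsilyloxy)-5-iodo-4,4-dimethylpentyl]-2-methoxy-6-oxocyclohex-2-ene-1-carboxylate
Product: 16 allyl (5R,7S,11S)-7-(tert-butyldimethylsilyloxy)-11-hydroxy-9,9-dimethyl-4-oxobicyclo[5.4.0]undecane-5-carboxylate (cis-fused; C11 hydroxyl cis to the C5 ester), via enol ether alcohol 15 (not isolated)
Conditions: SmI2 (2.5 equiv), Fe(dbm)3 (2 mol%; dbm = dibenzoylmethanate), THF, −78 → 0 °C; then 0.5 M HCl, rt
Reagents that add atoms: water O
Why: Samarium diiodide intramolecular Barbier reaction (7-exo-trig addition of C10 to the C11 carbonyl, helped by the C9 gem-dimethyl group), in which chelation of trivalent samarium by the ketone and ester carbonyls holds the ester equatorial and the side chain axial, so that C10 adds from the chain face and sets C11 with the hydroxyl cis to the ester; the acidic quench hydrolyses the remaining enol ether to the C4 ketone.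

**Step 10**
Reactants: 16 allyl (5R,7S,11S)-7-(tert-butyldimethylsilyloxy)-11-hydroxy-9,9-dimethyl-4-oxobicyclo[5.4.0]undecane-5-carboxylate
Product: 17 allyl (4R,5S,7S,11S)-7-(tert-butyldimethylsilyloxy)-4,11-dihydroxy-9,9-dimethylbicyclo[5.4.0]undecane-5-carboxylate
Conditions: Me4NBH(OAc)3, MeCN/AcOH, −20 °C
Reagents that add atoms: none
Why: Evans–Saksena reduction, in which the C11 hydroxyl binds boron and delivers hydride to the C4 carbonyl from its own face, so the new C4 hydroxyl is anti to the C11 hydroxyl (trans to the ester, cis to C6), the arrangement that makes the later mesylate equatorial.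

**Step 11**
Reactants: 17 allyl (4R,5S,7S,11S)-7-(tert-butyldimethylsilyloxy)-4,11-dihydroxy-9,9-dimethylbicyclo[5.4.0]undecane-5-carboxylate
Product: 18 allyl (4R,5S,7S,11S)-7-(tert-butyldimethylsilyloxy)-11-hydroxy-4-(methanesulfonyloxy)-9,9-dimethylbicyclo[5.4.0]undecane-5-carboxylate
Conditions: MsCl (1.3 equiv), Et3N, CH2Cl2, −20 → 0 °C
Reagents that add atoms: methanesulfonyl chloride CS(=O)(=O)Cl
Why: Sulfonylation through sulfene of the secondary C4 alcohol only, the tertiary ring-fusion alcohol being too hindered to react at this temperature; the configuration at C4 is retained.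

**Step 12**
Reactants: 18 allyl (4R,5S,7S,11S)-7-(tert-butyldimethylsilyloxy)-11-hydroxy-4-(methanesulfonyloxy)-9,9-dimethylbicyclo[5.4.0]undecane-5-carboxylate
Product: 19 allyl (4E,7S)-7-(tert-butyldimethylsilyloxy)-9,9-dimethyl-11-oxocycloundec-4-ene-5-carboxylate (C3 cis to C6)
Conditions: KOtBu (1.05 equiv), THF, −20 → 0 °C
Reagents that add atoms: none
Why: KOtBu deprotonates the tertiary C11 hydroxyl and the alkoxide pushes into the C5–C11 bond, which breaks as the C4 mesylate leaves, so the C11 carbonyl and the C4=C5 alkene form together in a Grob (Wharton-type) fragmentation of a 1,3-hydroxy sulfonate; because C5 bears the ester, retro-aldol to the ester enolate followed by E1cB loss of mesylate is a second channel to the same product. No ring is closed here: the eleven-membered ring appears because the bond shared by the six- and seven-membered rings is cut, so the medium ring is never formed against entropy. No stereocentre is created; C4, C5 and C11 are erased and C7 is untouched. The selectivity needed is the alkene geometry, and the cis ring fusion secures it: in the chair with C6 axial and the ester equatorial on C5 the mesylate is equatorial and anti-periplanar to C5–C11, and the groups gauche across C4–C5 (C3 and C6) end up cis. The stepwise channel should converge on the same isomer, which is the more stable 2-alkyl enoate with C3 trans to the ester. The single equivalent of base ends as potassium methanesulfonate, so none is left to enolise the new ketone.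

**Step 13**
Reactants: 19 allyl (4E,7S)-7-(tert-butyldimethylsilyloxy)-9,9-dimethyl-11-oxocycloundec-4-ene-5-carboxylate
Product: 20 allyl (4E,7S)-7-hydroxy-9,9-dimethyl-11-oxocycloundec-4-ene-5-carboxylate
Conditions: HF·pyridine, pyridine, THF, 0 °C
Reagents that add atoms: none
Why: Fluoride-driven cleavage of the silyl ether under buffered, weakly acidic conditions, which avoid a free alkoxide that could lactonise onto the C5 ester.

**Step 14**
Reactants: 20 allyl (4E,7S)-7-hydroxy-9,9-dimethyl-11-oxocycloundec-4-ene-5-carboxylate; 21 angelic acid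
Product: 23 allyl (4E,7S)-9,9-dimethyl-7-[(Z)-2-methylbut-2-enoyloxy]-11-oxocycloundec-4-ene-5-carboxylate, via mixed anhydride 22 (not isolated)
Conditions: 2,4,6-trichlorobenzoyl chloride, Et3N, toluene, rt; then 20, 75 °C
Reagents that add atoms: none
Why: Yamaguchi esterification through the mixed anhydride without a nucleophilic catalyst, conditions that should keep the Z geometry of the angelate; acylation at oxygen retains C7.

**Step 15**
Reactants: 23 allyl (4E,7S)-9,9-dimethyl-7-[(Z)-2-methylbut-2-enoyloxy]-11-oxocycloundec-4-ene-5-carboxylate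
Product: 27 allyl (4E,7S)-9,9-dimethyl-7-[(Z)-2-methylbut-2-enoyloxy]-1-methylene-11-oxocycloundec-4-ene-5-carboxylate, via lithium enolate 24 (not isolated), via Mannich base 25 (not isolated), via ammonium iodide 26 (not isolated)
Conditions: LiN(SiMe3)2 (1.05 equiv), THF, −78 °C; CH2=NMe2+ I−, −78 → 0 °C; MeI, rt; aq. NaHCO3, CH2Cl2, rt
Reagents that add atoms: Eschenmoser's salt C=[N+](C)C.[I-]
Why: Eschenmoser methylenation, in which kinetic deprotonation goes to C1 because the C10 hydrogens are shielded by the C9 gem-dimethyl group and the ester γ-hydrogens are far less acidic, followed by Mannich reaction of the enolate, N-methylation and E1cB elimination to the exocyclic enone.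

**Step 16**
Reactants: 27 allyl (4E,7S)-9,9-dimethyl-7-[(Z)-2-methylbut-2-enoyloxy]-1-methylene-11-oxocycloundec-4-ene-5-carboxylate
Product: 28 allyl (4E,7S,11S)-11-hydroxy-9,9-dimethyl-7-[(Z)-2-methylbut-2-enoyloxy]-1-methylenecycloundec-4-ene-5-carboxylate
Conditions: (R)-1-methyl-3,3-diphenyltetrahydro-1H,3H-pyrrolo[1,2-c][1,3,2]oxazaborole (0.3 equiv), catecholborane, toluene, −78 °C
Reagents that add atoms: none
Why: Corey–Bakshi–Shibata reduction under catalyst control, in which the alkene carbon C1 acts as the large group and the C10 methylene as the small one, so the (R)-oxazaborolidine should deliver hydride to the face that gives the (S)-C11 alcohol; catecholborane at −78 °C leaves the other alkenes and the esters alone.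

**Step 17**
Reactants: 28 allyl (4E,7S,11S)-11-hydroxy-9,9-dimethyl-7-[(Z)-2-methylbut-2-enoyloxy]-1-methylenecycloundec-4-ene-5-carboxylate
Product: 29 (4E,7S,11S)-11-hydroxy-9,9-dimethyl-7-[(Z)-2-methylbut-2-enoyloxy]-1-methylenecycloundec-4-ene-5-carboxylic acid (CNP0263820.1)
Conditions: Pd(PPh3)4 (5 mol%), morpholine, THF, rt; then pH 4 buffer
Reagents that add atoms: none
Why: Deallylation through a π-allyl complex of zerovalent palladium (Tsuji–Trost type) with morpholine as the allyl acceptor; the neutral conditions spare the angelate, the allylic alcohol and both alkenes.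

**Compound list**
1 | 2,2-dimethylpent-4-enoic acid | C=CCC(C)(C)C(=O)O | starting material
2 | 2,2-dimethylpent-4-en-1-ol | C=CCC(C)(C)CO | intermediate
3 | 5-iodo-4,4-dimethylpent-1-ene | C=CCC(C)(C)CI | intermediate
4 | racemic 1-bromo-5-iodo-4,4-dimethylpentan-2-ol (bromohydrin, major regioisomer; not isolated) | OC(CBr)CC(C)(C)CI | intermediate
5 | racemic 2-(3-iodo-2,2-dimethylpropyl)oxirane | ICC(C)(C)CC1CO1 | intermediate
6 | (S)-2-(3-iodo-2,2-dimethylpropyl)oxirane | ICC(C)(C)C[C@H]1CO1 | intermediate
7 | (S)-1,5-diiodo-4,4-dimethylpentan-2-ol | IC[C@@H](O)CC(C)(C)CI | intermediate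
8 | (S)-tert-butyl[(1,5-diiodo-4,4-dimethylpentan-2-yl)oxy]dimethylsilane | IC[C@@H](O[Si](C)(C)C(C)(C)C)CC(C)(C)CI | intermediate
9 | 2,6-dimethoxybenzoic acid | COc1cccc(OC)c1C(=O)O | starting material
10 | allyl bromide | C=CCBr | starting material
11 | dilithium 2,6-dimethoxycyclohexa-2,5-dien-1-ide-1-carboxylate (Birch dianion; not isolated) | [Li+].[Li+].[O-]C(=O)[C-]1C(OC)=CCC=C1OC | intermediate
12 | lithium 1-[(2R)-2-(tert-butyldimethylsilyloxy)-5-iodo-4,4-dimethylpentyl]-2,6-dimethoxycyclohexa-2,5-diene-1-carboxylate (not isolated) | [Li+].[O-]C(=O)C1(C[C@@H](O[Si](C)(C)C(C)(C)C)CC(C)(C)CI)C(OC)=CCC=C1OC | intermediate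
13 | allyl 1-[(2R)-2-(tert-butyldimethylsilyloxy)-5-iodo-4,4-dimethylpentyl]-2,6-dimethoxycyclohexa-2,5-diene-1-carboxylate | C=CCOC(=O)C1(C[C@@H](O[Si](C)(C)C(C)(C)C)CC(C)(C)CI)C(OC)=CCC=C1OC | intermediate
14 | allyl (1S)-1-[(2R)-2-(tert-butyldimethylsilyloxy)-5-iodo-4,4-dimethylpentyl]-2-methoxy-6-oxocyclohex-2-ene-1-carboxylate | O=C1CCC=C(OC)[C@@]1(C(=O)OCC=C)C[C@@H](O[Si](C)(C)C(C)(C)C)CC(C)(C)CI | intermediate
15 | allyl (5R,7S,11S)-7-(tert-butyldimethylsilyloxy)-11-hydroxy-4-methoxy-9,9-dimethylbicyclo[5.4.0]undec-3-ene-5-carboxylate (cis-fused; not isolated) | O[C@]12CCC=C(OC)[C@@]1(C(=O)OCC=C)C[C@@H](O[Si](C)(C)C(C)(C)C)CC(C)(C)C2 | intermediate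
16 | allyl (5R,7S,11S)-7-(tert-butyldimethylsilyloxy)-11-hydroxy-9,9-dimethyl-4-oxobicyclo[5.4.0]undecane-5-carboxylate | O[C@]12CCCC(=O)[C@@]1(C(=O)OCC=C)C[C@@H](O[Si](C)(C)C(C)(C)C)CC(C)(C)C2 | intermediate
17 | allyl (4R,5S,7S,11S)-7-(tert-butyldimethylsilyloxy)-4,11-dihydroxy-9,9-dimethylbicyclo[5.4.0]undecane-5-carboxylate | O[C@]12CCC[C@@H](O)[C@@]1(C(=O)OCC=C)C[C@@H](O[Si](C)(C)C(C)(C)C)CC(C)(C)C2 | intermediate
18 | allyl (4R,5S,7S,11S)-7-(tert-butyldimethylsilyloxy)-11-hydroxy-4-(methanesulfonyloxy)-9,9-dimethylbicyclo[5.4.0]undecane-5-carboxylate (key-step precursor) | O[C@]12CCC[C@@H](OS(C)(=O)=O)[C@@]1(C(=O)OCC=C)C[C@@H](O[Si](C)(C)C(C)(C)C)CC(C)(C)C2 | intermediate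
19 | allyl (4E,7S)-7-(tert-butyldimethylsilyloxy)-9,9-dimethyl-11-oxocycloundec-4-ene-5-carboxylate (key-step product) | O=C1CCC/C=C(/C(=O)OCC=C)C[C@@H](O[Si](C)(C)C(C)(C)C)CC(C)(C)C1 | intermediate
20 | allyl (4E,7S)-7-hydroxy-9,9-dimethyl-11-oxocycloundec-4-ene-5-carboxylate | O=C1CCC/C=C(/C(=O)OCC=C)C[C@@H](O)CC(C)(C)C1 | intermediate
21 | angelic acid, (Z)-2-methylbut-2-enoic acid | C/C=C(/C)C(=O)O | starting material
22 | (Z)-2-methylbut-2-enoic 2,4,6-trichlorobenzoic anhydride (not isolated) | C/C=C(/C)C(=O)OC(=O)c1c(Cl)cc(Cl)cc1Cl | intermediate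
23 | allyl (4E,7S)-9,9-dimethyl-7-[(Z)-2-methylbut-2-enoyloxy]-11-oxocycloundec-4-ene-5-carboxylate | O=C1CCC/C=C(/C(=O)OCC=C)C[C@@H](OC(=O)/C(C)=C\C)CC(C)(C)C1 | intermediate
24 | lithium C1–C11 enolate of 23 (not isolated) | [Li+].[O-]C1=CCC/C=C(/C(=O)OCC=C)C[C@@H](OC(=O)/C(C)=C\C)CC(C)(C)C1 | intermediate
25 | allyl (4E,7S)-1-(dimethylaminomethyl)-9,9-dimethyl-7-[(Z)-2-methylbut-2-enoyloxy]-11-oxocycloundec-4-ene-5-carboxylate (C1 epimers; not isolated) | O=C1C(CN(C)C)CC/C=C(/C(=O)OCC=C)C[C@@H](OC(=O)/C(C)=C\C)CC(C)(C)C1 | intermediate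
26 | trimethylammonium iodide of 25 (not isolated) | O=C1C(C[N+](C)(C)C)CC/C=C(/C(=O)OCC=C)C[C@@H](OC(=O)/C(C)=C\C)CC(C)(C)C1.[I-] | intermediate
27 | allyl (4E,7S)-9,9-dimethyl-7-[(Z)-2-methylbut-2-enoyloxy]-1-methylene-11-oxocycloundec-4-ene-5-carboxylate | C=C1CC/C=C(/C(=O)OCC=C)C[C@@H](OC(=O)/C(C)=C\C)CC(C)(C)CC1=O | intermediate
28 | allyl (4E,7S,11S)-11-hydroxy-9,9-dimethyl-7-[(Z)-2-methylbut-2-enoyloxy]-1-methylenecycloundec-4-ene-5-carboxylate | C=C1CC/C=C(/C(=O)OCC=C)C[C@@H](OC(=O)/C(C)=C\C)CC(C)(C)C[C@@H]1O | intermediate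
29 | (4E,7S,11S)-11-hydroxy-9,9-dimethyl-7-[(Z)-2-methylbut-2-enoyloxy]-1-methylenecycloundec-4-ene-5-carboxylic acid | C=C1CC/C=C(/C(=O)O)C[C@@H](OC(=O)/C(C)=C\C)CC(C)(C)C[C@@H]1O | target

Total step count: 17. Longest linear sequence: 17 steps (1 to 29); 9, 10 and 21 enter as purchased materials.

**Steps most likely to fail**

Step 9. The C10 radical or organosamarium may be quenched before it closes the seven-membered ring, which would give simple reduction of the C–I bond or of the ketone. The closure would then be run as a polar reaction. Compound 14 is treated with t-BuLi (2.1 equiv) in Et2O/pentane at −100 °C, where iodine–lithium exchange at the primary iodide should outrun addition to the hindered ketone and ester. The neopentyllithium adds to C11 on warming to −78 °C (halogen–metal-exchange-initiated cyclisation of an iodo ketone). The lithium alkoxide of 15 is hydrolysed with dilute HCl as in step 9 and the route is rejoined at 16. This detour forms no compound outside the list (F0).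

Step 7. Substitution at the β-branched, β-silyloxy C6 iodide by the hindered dianion may be slow, so that proton transfer or elimination takes over. The C5–C6 bond would then be made by epoxide opening. The fallback sets out from epoxide 6 and acid 9. Dianion 11 is generated as before, NH3 is removed, and 6 is added in THF, where attack at its unsubstituted terminus should give the dilithium alkoxide carboxylate F1. Both oxygens are silylated (TBSOTf, 2,6-lutidine) to the silyl ether silyl ester F2. Aqueous K2CO3 in MeOH cleaves only the silyl ester, and the carboxylate is allylated with 10 in DMF to rejoin the route at 13. Steps 5 and 6 are then not needed.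

Step 12. Under the potassium alkoxide the stepwise channel may erode the alkene geometry, or the freed keto enoate may condense across the ring.

**Further compounds**
F0 | step 9 | none | none
F1 | step 7 | dilithium 1-[(2R)-5-iodo-4,4-dimethyl-2-oxidopentyl]-2,6-dimethoxycyclohexa-2,5-diene-1-carboxylate | [Li+].[Li+].[O-]C(=O)C1(C[C@@H]([O-])CC(C)(C)CI)C(OC)=CCC=C1OC
F2 | step 7 | tert-butyldimethylsilyl 1-[(2R)-2-(tert-butyldimethylsilyloxy)-5-iodo-4,4-dimethylpentyl]-2,6-dimethoxycyclohexa-2,5-diene-1-carboxylate | CC(C)(C)[Si](C)(C)OC(=O)C1(C[C@@H](O[Si](C)(C)C(C)(C)C)CC(C)(C)CI)C(OC)=CCC=C1OC
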